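Ring B is disconnected across C4'–C5' back to a squarate-derived cyclobutenone. Its three contiguous oxygens at C2', C3' and C4' are the two alkoxy carbons and the carbonyl of the four-membered ring, the carbinol carbon becomes C1', and the CH=CH of a dienyl side chain becomes C6' and C5', with the quaternary 1,1-dimethylallyl carbon already attached. One thermal operation (ring opening, 6π closure, aromatisation) builds the pentasubstituted arene with O4' free for methylation and O1' silylated as the later triflate handle. The precursor is a 4-dienyl-4-silyloxy-2,3-diisopropoxycyclobutenone. Suzuki coupling to a 3-iodochromone and transfer hydrogenation/reoxidation then set C3 (S).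

Key step: step 6

Remark on the chemistry: C3 of the target is read from the SMILES as S (priorities C4 > C2 > C1' > H); compounds 7, 8, 9 and 11 are racemates whose single stereocentre is erased on aromatisation.

Step 1
Reactants: 1 2,2-dimethylbut-3-enoic acid
Product: 2 2,2-dimethylbut-3-en-1-ol
Conditions: LiAlH4, Et2O, 0 °C to reflux; aq. NaOH work-up
Reagents that add atoms: none
Why: Hydride reduction of a carboxylic acid with LiAlH4 gives the primary alcohol and leaves the isolated vinyl group untouched.

Step 2
Reactants: 2 2,2-dimethylbut-3-en-1-ol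
Product: 3 2,2-dimethylbut-3-enal
Conditions: (COCl)2, DMSO, CH2Cl2, −78 °C; Et3N, −78 °C to rt; used as a dried solution
Reagents that add atoms: none
Why: Swern oxidation stops at the aldehyde, which has no α-hydrogen and so can neither enolise nor move its alkene into conjugation; it is carried on in solution because it is volatile.

Step 3
Reactants: 3 2,2-dimethylbut-3-enal
Product: 4 (E)-1-iodo-3,3-dimethylpenta-1,4-diene
Conditions: CrCl2, CHI3, THF, 0 °C
Reagents that add atoms: iodoform, IC(I)I
Why: Takai olefination, in which a geminal dichromium carbenoid made from iodoform and divalent chromium adds to the aldehyde and eliminates, is E-selective (the more so for an α-branched aldehyde) and ignores the vinyl group.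

Step 4
Reactants: 4 (E)-1-iodo-3,3-dimethylpenta-1,4-diene; 5 diisopropyl squarate
Product: 8 rac-4-[(E)-3,3-dimethylpenta-1,4-dien-1-yl]-4-hydroxy-2,3-diisopropoxycyclobut-2-en-1-one, via alkenyllithium 6 (not isolated), via lithium alkoxide 7 (not isolated)
Conditions: t-BuLi (2 equiv), Et2O, −78 °C; then 5, THF, −78 °C; NH4Cl (aq) quench at −78 °C
Reagents that add atoms: none
Why: Iodine–lithium exchange keeps the E geometry, and 1,2-addition of the alkenyllithium to one carbonyl of the symmetric squarate at −78 °C is a standard single addition with no regiochemical question, giving a racemic carbinol centre that does not matter.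

Step 5
Reactants: 8 rac-4-[(E)-3,3-dimethylpenta-1,4-dien-1-yl]-4-hydroxy-2,3-diisopropoxycyclobut-2-en-1-one
Product: 9 rac-4-(tert-butyldimethylsilyloxy)-4-[(E)-3,3-dimethylpenta-1,4-dien-1-yl]-2,3-diisopropoxycyclobut-2-en-1-one
Conditions: TBSOTf, 2,6-lutidine, CH2Cl2, −78 to 0 °C
Reagents that add atoms: tert-butyldimethylsilyl trifluoromethanesulfonate, CC(C)(C)[Si](C)(C)OS(=O)(=O)C(F)(F)F
Why: Silyl triflate silylation of a hindered tertiary alcohol under excess 2,6-lutidine in the cold should outrun acid-triggered rearrangement of the hydroxycyclobutenone, and it tags the future O1' so that it emerges protected from the ring expansion.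

Step 6
Reactants: 9 rac-4-(tert-butyldimethylsilyloxy)-4-[(E)-3,3-dimethylpenta-1,4-dien-1-yl]-2,3-diisopropoxycyclobut-2-en-1-one
Product: 12 4-(tert-butyldimethylsilyloxy)-2,3-diisopropoxy-6-(2-methylbut-3-en-2-yl)phenol, via dienylketene 10 (not isolated), via cyclohexadienone 11 (not isolated)
Conditions: PhMe (0.02 M, degassed), 110 °C
Reagents that add atoms: none
Why: Relief of ring strain drives a thermal conrotatory 4π electrocyclic opening of the C1–C4 bond of 9 to dienylketene 10, which closes by a thermal disrotatory 6π electrocyclisation that joins the ketene carbon (future C4') to the alkene CH carrying the quaternary carbon (future C5'); the resulting cyclohexa-2,4-dienone 11 aromatises by proton shift to phenol 12. The closest known reaction type is the Moore ring expansion of 4-alkenyl-4-hydroxy- or 4-silyloxycyclobutenones made from squarate esters. The one ring closed is the six-membered carbocycle of ring B, formed in the hexatriene-to-cyclohexadiene (6π, disrotatory) mode. No stereocentre is created that survives, since the carbinol carbon becomes sp2 on opening and the sp3 carbon of 11 is lost on tautomerisation. The step needs torquoselectivity, which the donor silyloxy group at C4 secures by rotating outward and so turning the dienyl arm inward next to the ketene, while the E alkene keeps the bulky quaternary group on the outside of the closing triene. It also needs chemoselectivity, which the CMe2 carbon secures by taking the terminal vinyl group out of conjugation so that only the conjugated alkene can enter the 6π array, with aromatisation as the irreversible sink should dienone 11 begin to shuttle its allyl group by [3,3] shifts.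

Step 7
Reactants: 12 4-(tert-butyldimethylsilyloxy)-2,3-diisopropoxy-6-(2-methylbut-3-en-2-yl)phenol
Product: 13 tert-butyl[2,3-diisopropoxy-4-methoxy-5-(2-methylbut-3-en-2-yl)phenoxy]dimethylsilane
Conditions: MeI, K2CO3, acetone (dry, degassed), 55 °C
Reagents that add atoms: iodomethane, CI
Why: Williamson methylation of the only free phenol (O4'), under a weak base in dry acetone that should leave the aryl silyl ether in place and avoid silyl scrambling.

Step 8
Reactants: 13 tert-butyl[2,3-diisopropoxy-4-methoxy-5-(2-methylbut-3-en-2-yl)phenoxy]dimethylsilane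
Product: 15 2,3-diisopropoxy-4-methoxy-5-(2-methylbut-3-en-2-yl)phenyl trifluoromethanesulfonate, via ammonium phenoxide 14 (not isolated)
Conditions: TBAF, THF, 0 °C; then PhNTf2, rt
Reagents that add atoms: N-phenylbis(trifluoromethanesulfonimide), O=S(=O)(N(c1ccccc1)S(=O)(=O)C(F)(F)F)C(F)(F)F
Why: Fluoride cleaves the aryl silyl ether to the tetrabutylammonium phenoxide, which is sulfonylated in the same flask by PhNTf2, a standard phenol triflation at an oxygen with only one ortho substituent.

Step 9
Reactants: 15 2,3-diisopropoxy-4-methoxy-5-(2-methylbut-3-en-2-yl)phenyl trifluoromethanesulfonate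
Product: 16 2-[2,3-diisopropoxy-4-methoxy-5-(2-methylbut-3-en-2-yl)phenyl]-4,4,5,5-tetramethyl-1,3,2-dioxaborolane
Conditions: B2pin2, PdCl2(dppf) (5 mol%), KOAc, 1,4-dioxane, 90 °C
Reagents that add atoms: bis(pinacolato)diboron, CC1(C)OB(OC1(C)C)B1OC(C)(C)C(C)(C)O1
Why: Miyaura borylation of an aryl triflate, in which the weak acetate base permits boryl transfer but not onward biaryl coupling, and the hindered unconjugated vinyl group is a poor Heck partner.

Step 10
Reactants: 17 2,4-dihydroxyacetophenone
Product: 18 2-hydroxy-4-isopropoxyacetophenone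
Conditions: 2-bromopropane, K2CO3, DMF, 50 °C
Reagents that add atoms: 2-bromopropane, CC(C)Br
Why: Williamson alkylation selective for the 4-hydroxyl, because the 2-hydroxyl is held in a hydrogen bond to the acetyl carbonyl and is the poorer nucleophile.

Step 11
Reactants: 18 2-hydroxy-4-isopropoxyacetophenone
Product: 20 3-iodo-7-isopropoxy-4H-chromen-4-one, via enaminone 19 (not isolated)
Conditions: DMF-DMA, 95 °C; concentrate; then I2, CHCl3, rt
Reagents that add atoms: N,N-dimethylformamide dimethyl acetal, COC(OC)N(C)C; iodine, II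
Why: Condensation of the methyl ketone with the amide acetal gives the enaminone, and iodine then triggers α-iodination, closure of the phenol oxygen onto the iminium carbon and loss of dimethylamine, the standard enaminone iodocyclisation to 3-iodochromones.

Step 12
Reactants: 16 2-[2,3-diisopropoxy-4-methoxy-5-(2-methylbut-3-en-2-yl)phenyl]-4,4,5,5-tetramethyl-1,3,2-dioxaborolane; 20 3-iodo-7-isopropoxy-4H-chromen-4-one
Product: 21 3-[2,3-diisopropoxy-4-methoxy-5-(2-methylbut-3-en-2-yl)phenyl]-7-isopropoxy-4H-chromen-4-one
Conditions: PdCl2(dppf) (5 mol%), K2CO3, 1,4-dioxane/H2O, 80 °C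
Reagents that add atoms: none
Why: Suzuki–Miyaura coupling of a 3-iodochromone with an arylboronate is the standard isoflavone construction, with fast oxidative addition into the iodoenone C–I bond and a boronate that carries only one ortho substituent.

Step 13
Reactants: 21 3-[2,3-diisopropoxy-4-methoxy-5-(2-methylbut-3-en-2-yl)phenyl]-7-isopropoxy-4H-chromen-4-one
Product: 22 3-[2,3-dihydroxy-4-methoxy-5-(2-methylbut-3-en-2-yl)phenyl]-7-hydroxy-4H-chromen-4-one
Conditions: BCl3 (excess), CH2Cl2, −78 to 0 °C; aqueous work-up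
Reagents that add atoms: none
Why: BCl3 cleaves secondary alkyl aryl ethers through ionisation to 2-chloropropane far faster than it cleaves methyl aryl ethers in the cold, so the three isopropyl groups should leave while the C4' methyl ether and the monosubstituted alkene stay, and the step is placed on the achiral isoflavone so that no stereocentre meets the Lewis acid.

Step 14
Reactants: 22 3-[2,3-dihydroxy-4-methoxy-5-(2-methylbut-3-en-2-yl)phenyl]-7-hydroxy-4H-chromen-4-one
Product: 23 7-(tert-butyldimethylsilyloxy)-3-[2,3-bis(tert-butyldimethylsilyloxy)-4-methoxy-5-(2-methylbut-3-en-2-yl)phenyl]-4H-chromen-4-one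
Conditions: TBSOTf, 2,6-lutidine, CH2Cl2, 0 °C to rt
Reagents that add atoms: tert-butyldimethylsilyl trifluoromethanesulfonate, CC(C)(C)[Si](C)(C)OS(=O)(=O)C(F)(F)F
Why: Silyl triflate silylation covers all three phenols, including the crowded catechol pair, with groups that tolerate formate reduction and oxidation and later leave under non-basic fluoride.

Step 15
Reactants: 23 7-(tert-butyldimethylsilyloxy)-3-[2,3-bis(tert-butyldimethylsilyloxy)-4-methoxy-5-(2-methylbut-3-en-2-yl)phenyl]-4H-chromen-4-one
Product: 25 (3S,4S)-7-(tert-butyldimethylsilyloxy)-3-[2,3-bis(tert-butyldimethylsilyloxy)-4-methoxy-5-(2-methylbut-3-en-2-yl)phenyl]chroman-4-ol, via racemic isoflavanone 24 (not isolated)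
Conditions: RuCl(p-cymene)[(S,S)-TsDPEN] (5 mol%), HCO2H/Et3N (5:2), EtOAc, 40 °C
Reagents that add atoms: none
Why: In this asymmetric transfer hydrogenation with dynamic kinetic resolution the ruthenium hydride first reduces the chromone C2=C3 bond to isoflavanone 24, whose C3 epimerises quickly under Et3N, and the (S,S) catalyst then reduces one enantiomer faster, delivering hydride to the carbonyl face that gives the 4S carbinol (as it does for 4-chromanone) and anti to the aryl group, so the cis (3S,4S) alcohol should result while the isolated vinyl group is inert.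

Step 16
Reactants: 25 (3S,4S)-7-(tert-butyldimethylsilyloxy)-3-[2,3-bis(tert-butyldimethylsilyloxy)-4-methoxy-5-(2-methylbut-3-en-2-yl)phenyl]chroman-4-ol
Product: 26 (3S)-7-(tert-butyldimethylsilyloxy)-3-[2,3-bis(tert-butyldimethylsilyloxy)-4-methoxy-5-(2-methylbut-3-en-2-yl)phenyl]chroman-4-one
Conditions: Dess–Martin periodinane, NaHCO3, CH2Cl2, 0 °C
Reagents that add atoms: none
Why: Dess–Martin oxidation under bicarbonate buffering restores the C4 ketone under near-neutral conditions that should not enolise the product, so the C3 configuration set in step 15 is carried over unchanged.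

Step 17
Reactants: 26 (3S)-7-(tert-butyldimethylsilyloxy)-3-[2,3-bis(tert-butyldimethylsilyloxy)-4-methoxy-5-(2-methylbut-3-en-2-yl)phenyl]chroman-4-one
Product: 27 (3S)-3-[2,3-dihydroxy-4-methoxy-5-(2-methylbut-3-en-2-yl)phenyl]-7-hydroxychroman-4-one
Conditions: HF·pyridine, pyridine, THF, 0 °C to rt
Reagents that add atoms: none
Why: Fluoride cleavage of aryl silyl ethers with pyridine-buffered HF is slightly acidic and never basic, so the enolisable C3 centre next to the ketone should keep its configuration.

Compound list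
1 | 2,2-dimethylbut-3-enoic acid | C=CC(C)(C)C(=O)O | starting material
2 | 2,2-dimethylbut-3-en-1-ol | C=CC(C)(C)CO | intermediate
3 | 2,2-dimethylbut-3-enal | C=CC(C)(C)C=O | intermediate
4 | (E)-1-iodo-3,3-dimethylpenta-1,4-diene | C=CC(C)(C)/C=C/I | intermediate
5 | diisopropyl squarate (3,4-diisopropoxycyclobut-3-ene-1,2-dione) | CC(C)OC1=C(OC(C)C)C(=O)C1=O | starting material
6 | [(E)-3,3-dimethylpenta-1,4-dien-1-yl]lithium | C=CC(C)(C)/C=C/[Li] | intermediate
7 | lithium alkoxide of 8 (racemic) | C=CC(C)(C)/C=C/C1([O-])C(=O)C(OC(C)C)=C1OC(C)C.[Li+] | intermediate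
8 | rac-4-[(E)-3,3-dimethylpenta-1,4-dien-1-yl]-4-hydroxy-2,3-diisopropoxycyclobut-2-en-1-one | C=CC(C)(C)/C=C/C1(O)C(=O)C(OC(C)C)=C1OC(C)C | intermediate
9 | rac-4-(tert-butyldimethylsilyloxy)-4-[(E)-3,3-dimethylpenta-1,4-dien-1-yl]-2,3-diisopropoxycyclobut-2-en-1-one | C=CC(C)(C)/C=C/C1(O[Si](C)(C)C(C)(C)C)C(=O)C(OC(C)C)=C1OC(C)C | intermediate
10 | (3Z,5E)-4-(tert-butyldimethylsilyloxy)-2,3-diisopropoxy-7,7-dimethylnona-1,3,5,8-tetraen-1-one (dienylketene) | O=C=C(OC(C)C)/C(OC(C)C)=C(\C=C\C(C)(C)C=C)O[Si](C)(C)C(C)(C)C | intermediate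
11 | rac-4-(tert-butyldimethylsilyloxy)-2,3-diisopropoxy-6-(2-methylbut-3-en-2-yl)cyclohexa-2,4-dien-1-one | C=CC(C)(C)C1C=C(O[Si](C)(C)C(C)(C)C)C(OC(C)C)=C(OC(C)C)C1=O | intermediate
12 | 4-(tert-butyldimethylsilyloxy)-2,3-diisopropoxy-6-(2-methylbut-3-en-2-yl)phenol | C=CC(C)(C)c1cc(O[Si](C)(C)C(C)(C)C)c(OC(C)C)c(OC(C)C)c1O | intermediate
13 | tert-butyl[2,3-diisopropoxy-4-methoxy-5-(2-methylbut-3-en-2-yl)phenoxy]dimethylsilane | C=CC(C)(C)c1cc(O[Si](C)(C)C(C)(C)C)c(OC(C)C)c(OC(C)C)c1OC | intermediate
14 | tetrabutylammonium 2,3-diisopropoxy-4-methoxy-5-(2-methylbut-3-en-2-yl)phenoxide | C=CC(C)(C)c1cc([O-])c(OC(C)C)c(OC(C)C)c1OC.CCCC[N+](CCCC)(CCCC)CCCC | intermediate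
15 | 2,3-diisopropoxy-4-methoxy-5-(2-methylbut-3-en-2-yl)phenyl trifluoromethanesulfonate | C=CC(C)(C)c1cc(OS(=O)(=O)C(F)(F)F)c(OC(C)C)c(OC(C)C)c1OC | intermediate
16 | 2-[2,3-diisopropoxy-4-methoxy-5-(2-methylbut-3-en-2-yl)phenyl]-4,4,5,5-tetramethyl-1,3,2-dioxaborolane | C=CC(C)(C)c1cc(B2OC(C)(C)C(C)(C)O2)c(OC(C)C)c(OC(C)C)c1OC | intermediate
17 | 2,4-dihydroxyacetophenone | CC(=O)c1ccc(O)cc1O | starting material
18 | 2-hydroxy-4-isopropoxyacetophenone | CC(=O)c1ccc(OC(C)C)cc1O | intermediate
19 | (E)-3-(dimethylamino)-1-(2-hydroxy-4-isopropoxyphenyl)prop-2-en-1-one | CN(C)/C=C/C(=O)c1ccc(OC(C)C)cc1O | intermediate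
20 | 3-iodo-7-isopropoxy-4H-chromen-4-one | CC(C)Oc1ccc2c(=O)c(I)coc2c1 | intermediate
21 | 3-[2,3-diisopropoxy-4-methoxy-5-(2-methylbut-3-en-2-yl)phenyl]-7-isopropoxy-4H-chromen-4-one | C=CC(C)(C)c1cc(-c2coc3cc(OC(C)C)ccc3c2=O)c(OC(C)C)c(OC(C)C)c1OC | intermediate
22 | 3-[2,3-dihydroxy-4-methoxy-5-(2-methylbut-3-en-2-yl)phenyl]-7-hydroxy-4H-chromen-4-one | C=CC(C)(C)c1cc(-c2coc3cc(O)ccc3c2=O)c(O)c(O)c1OC | intermediate
23 | 7-(tert-butyldimethylsilyloxy)-3-[2,3-bis(tert-butyldimethylsilyloxy)-4-methoxy-5-(2-methylbut-3-en-2-yl)phenyl]-4H-chromen-4-one | C=CC(C)(C)c1cc(-c2coc3cc(O[Si](C)(C)C(C)(C)C)ccc3c2=O)c(O[Si](C)(C)C(C)(C)C)c(O[Si](C)(C)C(C)(C)C)c1OC | intermediate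
24 | rac-7-(tert-butyldimethylsilyloxy)-3-[2,3-bis(tert-butyldimethylsilyloxy)-4-methoxy-5-(2-methylbut-3-en-2-yl)phenyl]chroman-4-one | C=CC(C)(C)c1cc(C2COc3cc(O[Si](C)(C)C(C)(C)C)ccc3C2=O)c(O[Si](C)(C)C(C)(C)C)c(O[Si](C)(C)C(C)(C)C)c1OC | intermediate
25 | (3S,4S)-7-(tert-butyldimethylsilyloxy)-3-[2,3-bis(tert-butyldimethylsilyloxy)-4-methoxy-5-(2-methylbut-3-en-2-yl)phenyl]chroman-4-ol (3-aryl and 4-hydroxyl cis) | C=CC(C)(C)c1cc([C@H]2COc3cc(O[Si](C)(C)C(C)(C)C)ccc3[C@H]2O)c(O[Si](C)(C)C(C)(C)C)c(O[Si](C)(C)C(C)(C)C)c1OC | intermediate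
26 | (3S)-7-(tert-butyldimethylsilyloxy)-3-[2,3-bis(tert-butyldimethylsilyloxy)-4-methoxy-5-(2-methylbut-3-en-2-yl)phenyl]chroman-4-one | C=CC(C)(C)c1cc([C@H]2COc3cc(O[Si](C)(C)C(C)(C)C)ccc3C2=O)c(O[Si](C)(C)C(C)(C)C)c(O[Si](C)(C)C(C)(C)C)c1OC | intermediate
27 | (3S)-3-[2,3-dihydroxy-4-methoxy-5-(2-methylbut-3-en-2-yl)phenyl]-7-hydroxychroman-4-one | C=CC(C)(C)c1cc([C@H]2COc3cc(O)ccc3C2=O)c(O)c(O)c1OC | target

Total step count: 17.
Longest linear sequence: 15 steps (steps 1 to 9, then 12 to 17, from acid 1); the chromone branch (steps 10 and 11) joins at step 12.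

Steps most likely to fail

Step 6. The silyl group may be lost or may shuttle between the two para oxygens at 110 °C, which would erase the O1'/O4' distinction, and a slow closure of the crowded ketene would leave it open to dimerisation. The fallback sets out from hydroxycyclobutenone 8 and comes back at phenol 12. Heating 8 itself in degassed toluene at 110 °C, the parent form of this ring expansion with the free hydroxyl as the outward-rotating donor, should give the hydroquinone 2,3-diisopropoxy-5-(2-methylbut-3-en-2-yl)benzene-1,4-diol F1. The two hydroxyls are then told apart by sterics and no longer inside the thermolysis. TBSCl (1 equiv), imidazole, DMF, 0 °C should silylate the hydroxyl that has a ring hydrogen as neighbour (O1') and leave the one wedged between the isopropoxy group and the tert-alkyl group, which is 12.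

Step 15. The bulky 2'-silyloxy group may stall conjugate hydride transfer or blunt the face discrimination of the dynamic kinetic resolution, and the reoxidation that must follow adds a second chance to erode C3. The fallback sets out from isoflavone 23 and comes back at ketone 26, bypassing steps 15 and 16. Conjugate reduction of 23 with LiBH(s-Bu)3 (THF, −78 °C) and trapping of the enolate with allyl chloroformate should give the enol carbonate allyl 7-(tert-butyldimethylsilyloxy)-3-[2,3-bis(tert-butyldimethylsilyloxy)-4-methoxy-5-(2-methylbut-3-en-2-yl)phenyl]-2H-chromen-4-yl carbonate F2. Palladium-catalysed decarboxylative enantioselective protonation (Pd2(dba)3, t-Bu-PHOX, Meldrum's acid, 1,4-dioxane, rt), run with whichever ligand antipode proves to give the 3S ketone, should then deliver 26 directly.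

Step 12. Protodeboronation of the electron-rich, ortho-alkoxy boronate under aqueous base may outpace transmetalation, and hydroxide may open the pyrone ring of the iodochromone. The fallback sets out from iodochromone 20 and aryl triflate 15 and comes back at isoflavone 21, making step 9 unnecessary. Zinc insertion into 20 (Zn dust, LiCl, THF, rt) should give (7-isopropoxy-4-oxo-4H-chromen-3-yl)zinc iodide F3, which is joined to triflate 15 by Negishi coupling (Pd(OAc)2, SPhos, THF, 50 °C), so that ring B is the electrophile and no base or water is present.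

Further compounds
F1 | step 6 | 2,3-diisopropoxy-5-(2-methylbut-3-en-2-yl)benzene-1,4-diol | C=CC(C)(C)c1cc(O)c(OC(C)C)c(OC(C)C)c1O
F2 | step 15 | allyl 7-(tert-butyldimethylsilyloxy)-3-[2,3-bis(tert-butyldimethylsilyloxy)-4-methoxy-5-(2-methylbut-3-en-2-yl)phenyl]-2H-chromen-4-yl carbonate | C=CCOC(=O)OC1=C(c2cc(C(C)(C)C=C)c(OC)c(O[Si](C)(C)C(C)(C)C)c2O[Si](C)(C)C(C)(C)C)COc2cc(O[Si](C)(C)C(C)(C)C)ccc21
F3 | step 12 | (7-isopropoxy-4-oxo-4H-chromen-3-yl)zinc iodide | CC(C)Oc1ccc2c(=O)c([Zn]I)coc2c1
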